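The earlier runs and the new flask are calculated from invented constants; scatter was added.

In a one-step world, E + J → L, every E lost is one L made and one J spent, so the flask is reckoned from the balance of E, the limiting reagent, charged at 0.10 M, less than any J charge here.

| setting | south | west | south-east | gamma | epsilon | eta |
|---|---|---|---|---|---|---|
| E | 0.10 M | 0.10 M | 0.10 M | 0.10 M | 0.10 M | 0.10 M |
| J | 0.25 M | 0.66 M | 1.3 M | 0.200 M | 0.600 M | 1.80 M |
| remark | run made earlier | run made earlier | run made earlier |  |  |  |
| time |  |  |  | 2.5 d | 2.5 d | 2.5 d |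

| run | time / h | L / % | E / % |
|---|---|---|---|
| south | 4.00 | 5.9 | 94.6 |
| south | 10.0 | 16.8 | 84.0 |
| south | 20.0 | 26.4 | 70.0 |
| south | 30.0 | 39.1 | 60.8 |
| south | 40.0 | 47.1 | 52.5 |
| west | 3.00 | 13.7 | 87.7 |
| west | 6.00 | 24.3 | 76.7 |
| west | 12.0 | 40.8 | 58.2 |
| west | 20.0 | 61.2 | 39.6 |
| west | 40.0 | 81.9 | 16.9 |
| south-east | 4.00 | 30.7 | 68.5 |
| south-east | 10.0 | 61.4 | 38.7 |
| south-east | 20.0 | 83.8 | 17.2 |
| south-east | 30.0 | 91.8 | 6.7 |
| south-east | 40.0 | 95.4 | 2.6 |

(readings scatter by 1 percentage point)

- a reading or a percentage of L counts all its forms, free or not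

1. which of the two there is more of at the end, gamma (D / L)
2. which of the two there is more of at the end, epsilon (D / L)
3. which of the two there is more of at the end, eta (D / L)
4. how much L is there at the end, in percent of the E charged: gamma
5. how much L is there at the end, in percent of the E charged: epsilon
6. how much L is there at the end, in percent of the E charged: eta

That balance gives [J] = [J] at the start − the E lost. The ratio [J]/[E] then grows from its charged value exponentially, with exponent k × (J charge − E charge) × time. I solved this for each run's late reading of E and got 0.0723 L mol⁻¹ h⁻¹ (south), 0.0734 L mol⁻¹ h⁻¹ (west) and 0.0730 L mol⁻¹ h⁻¹ (south-east). Their mean is 0.0729 L mol⁻¹ h⁻¹, the balance constant, a reading with the scatter of its data. With it I reckoned E left at 47.7% in gamma, 9.54% in epsilon and 0.0558% in eta.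

Turned round: for D to beat L in eta, where I reckoned 0.0558% of E left, the gap in the balance of E (the charge less E and L) would have to pass half the charge within 2.5 d. The last south-east readings leave a gap of 2.00% after 40.0 h, and that gap stands on two readings, each with a scatter of 1 percentage point. The gap needed in eta runs 16.7 times faster than the one read in south-east, though south-east had less J than eta, so I expected L ahead in eta, and in gamma and epsilon, which had less J than south-east.

The forecast chose L, L and L for gamma, epsilon and eta, with L at 52% (49% to 55%), 89% (84% to 92%) and 93% (80% to 98%), and concluded “L remains dominant in all three”.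

The flasks gave L against D of 51.8% to 0.0183% in gamma, 89.7% to 0.191% in epsilon and 98.4% to 1.20% in eta. In the scheme, Z is the bis adduct and G the crystals of L.

    E + J → L (k = 0.0720 L mol⁻¹ h⁻¹)
    J + L → Z (k = 0.00230 L mol⁻¹ h⁻¹)
    J + Z → D (k = 0.0330 L mol⁻¹ h⁻¹)
    G ⇌ L, rate k4*(cs4 - [L]) while solid is left; crystals form when [L] > cs4 (solubility = 4.30 mM, k = 0.740 h⁻¹)

Gamma held 48% of its E against my 47.7%, and the same k gives 64.6% for gamma's neighbour with 0.12 M of J, which held 64.9%. Gamma, epsilon and eta had not come to rest at 2.5 d. Carried to 25.0 d, k leaves 0.635% of E in gamma, which held 0.686% then, with L risen to 98.6%. Epsilon's L rose to 96.9% by that time. Eta, 5.4 points above the forecast at 2.5 d, moved the other way: by 25.0 d its L had fallen to 89.5% and its D stood at 10.2%.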